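## Analysis of the target

The target 12 is a flavone. Benzene ring A (C4a, C5, C6, C7, C8, C8a) is fused to γ-pyrone ring C (O1, C2, C3, C4, C4a, C8a), and a 3',4'-dihydroxyphenyl ring B sits on C2. The molecule is flat and has no stereocentre and no alkene geometry to set, so every difficulty is one of regiochemistry and chemoselectivity. Five of the six ring A carbons are substituted: C4a bears acyl carbon C4, C5 bears OH, C6 bears OSO3H, C7 bears OH and C8a bears O1; only C8 bears hydrogen. Of the five phenolic oxygens only O6 is sulfated. O6 is the most hindered (flanked by O5 and O7) and less acidic than O7 and O4', so O-sulfation of the free pentaol would go elsewhere first. The aryl hydrogen sulfate is cleaved at S–O by acid, Lewis acids and hot protic media, whereas its monoanion is inert to alkali, amines and hydrogenolysis; the unmasked catechol and the 5,6,7-trioxygenated ring are oxidised by air in base. Once the sulfate is present only neutral or basic steps are allowed, which excludes the acid cyclodehydrations and Lewis acid dealkylations of usual flavone chemistry.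

Two features invite the plan:
- C6–O lies para to C8a–O1. In a ring A phenol that has no C4 yet, the axis C6···C8a makes O5/O7 and C4a/C8 pairwise equivalent.
- C4 is a lone carbonyl carbon between C4a and C3, ortho to O1. Ring C is therefore the sum of an ortho-iodophenol, carbon monoxide and a terminal alkyne.

## Retrosynthetic reasoning

**12 ⇒ 11 ⇒ 10.** The last cuts are the four O–CH2Ph bonds at O5, O7, O3' and O4' and the exchange of K+ for H+. Benzyl is chosen because hydrogenolysis is the one general phenol deprotection that is neutral and leaves an aryl sulfate anion untouched. The forward step must remove four benzyl groups from 10 without reducing C2=C3. It must then protonate salt 11 without hydrolysing it.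

**10 ⇒ 4 + 6 + 7 (key disconnection).** Three bonds of ring C are cut at once: C4a–C4, C4–C3 and O1–C2. This isolates C4 as carbon monoxide 7, ring B with C2 and C3 as alkyne 6, and ring A with O1 and the finished C6 sulfate as iodophenol 4.
- Other cuts of ring C (C2–C3 aldol, C3–C4 acyl transfer) need an acetophenone on ring A and end in an acidic or hot oxidative closure that endangers the sulfate.
- This cut runs in amine base from start to finish.
- Three small fragments, none with a ring still to be made, give the whole protected target in one operation, through ynone 8 and enaminone 9.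
- The forward reaction must insert 7 before the alkyne is transferred and must close ring C in the six-membered mode.

**4 ⇒ 3.** The C4a–I bond is cut. In 3 the para position of the phenol is occupied by the sulfate and the two ortho carbons (future C4a and C8) are equivalent, so electrophilic iodination can give only one regioisomer. The forward step only has to stop after one iodine.

**3 ⇒ 1 + 2.** The C6–O bond is cut, not the O6–S bond. An Elbs oxidation lets peroxydisulfate 2 deliver oxygen and sulfur together to the carbon para to a phenoxide, and that carbon is C6 when the phenoxide oxygen is the future O1. This is possible only before ring C exists: in a finished flavone O1 is no longer a phenoxide, and the 5-phenoxide would direct to C8. No hydroxyl has to be told apart from another, because O5 and O7 are already benzylated in commercial 1 and O6 arrives sulfated.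

**6 ⇒ 5.** The C2≡C3 triple bond is traced back to the formyl carbon of commercial aldehyde 5 by a one-carbon homologation. This leaves the benzyl ethers alone and needs no further protection.

## Alternatives that were turned down

**Alternative 1:** (textbook) The O6–S bond is cut last, and ring C is cut at C2–C3 and O1–C2.
- Forward: a Claisen–Schmidt condensation of 5 gives the 2'-hydroxychalcone A2. Oxidative cyclisation gives tetra-O-benzyl-6-hydroxyluteolin A1. O-sulfation of A1 gives 10.
- Turned down on redundancy: the shortest access to the ketone half of A2 is itself an Elbs oxidation whose aryl sulfate is hydrolysed. The S–O6 bond would be made, destroyed and then made again on the most hindered hydroxyl of A1.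
- Turned down on stability and length: A2 carries a free quinol unit that is prone to air oxidation in the alkali of the aldol step. The sequence is fully linear and about two steps longer.

**Alternative 2:** Ring C is cut at C8a–O1, C4a–C4 and O1–C2.
- Forward: fluoride-induced elimination of silyl triflate A3 gives aryne A4 (triple bond C4a≡C8a). The carboxylate of arylpropiolic acid A5 adds to it, the acyl group shifts from O to the aryl anion, and 6-endo closure gives flavone A6.
- The regiochemistry is right: the benzyloxy group on C5 beside the triple bond sends the oxygen nucleophile to C8a and leaves the carbanion on C4a.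
- Turned down on functional group tolerance: a sulfate cannot pass the organolithium, triflation and fluoride steps. O6 therefore needs its own orthogonal group, which must be told apart from O5 and O7 on a symmetric ring.
- Turned down on step economy: A3 costs about six steps, A6 still needs an acidic deprotection and the late hindered O-sulfation, and protonation of the aryl anion by A5 competes with the acyl shift. The precursor costs more than the key step wins.

**Alternative 3:** The skeleton is rearranged.
- Forward: 2 attacks the 5-phenoxide of tri-O-benzylluteolin A7 at C8 to give 8-sulfate A8. A Wessely–Moser rearrangement opens ring C to diketone A9 and recloses it on the former O5, which turns C8 into C6 and gives 6-sulfate A10.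
- Turned down on mechanism: opening and dehydrative reclosure of the pyrone need hot strong acid, under which S–O cleavage of an aryl sulfate is much faster than the rearrangement. In base A9 undergoes retro-Claisen cleavage instead of closing.
- Turned down on driving force and length: nothing in A9 clearly favours one of the two closures once O8 is sulfated, and A7 must first be built by a complete flavone synthesis.

Key step: step 4

## Route

Assumption: the target is wanted in the protonated form that is drawn. Potassium salt 11 is the robust storage form and is converted to 12 only at the very end.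

Step 1
Reactants: 1 3,5-bis(benzyloxy)phenol; 2 potassium peroxydisulfate (K2S2O8)
Product: 3 potassium 2,6-bis(benzyloxy)-4-hydroxyphenyl sulfate
Conditions: K2S2O8 (1.0 equiv, slow addition), KOH (5 equiv), H2O–pyridine, 0 °C to rt, 24 h; CO2 to pH 8; Et2O wash (returns unchanged 1); n-BuOH extraction
Reagents that add atoms: potassium peroxydisulfate 2, [K+].[K+].[O-]S(=O)(=O)OOS(=O)(=O)[O-]
Why: Elbs peroxydisulfate oxidation: the phenoxide of 1 attacks a peroxide oxygen of 2 through its para carbon and rearomatises to the aryl sulfate, which is normally hydrolysed with hot acid but is kept here by a neutral work-up. Para attack between two alkoxy groups is the known outcome for 2-hydroxy-4,6-dialkoxyacetophenones, and the sulfate monoanion and the benzyl ethers are inert to cold alkali.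

Step 2
Reactants: 3 potassium 2,6-bis(benzyloxy)-4-hydroxyphenyl sulfate
Product: 4 potassium 2,6-bis(benzyloxy)-4-hydroxy-3-iodophenyl sulfate
Conditions: N-iodosuccinimide (1.0 equiv), DMF, −20 to 0 °C, dark; aq KHCO3 work-up
Reagents that add atoms: N-iodosuccinimide, O=C1CCC(=O)N1I
Why: Electrophilic aromatic iodination of a phenol whose para position is blocked by the sulfate and whose two ortho carbons are equivalent, so only one regioisomer can form. One equivalent of a neutral iodonium source at low temperature should limit a second iodination and generates no acid that could touch the sulfate.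

Step 3
Reactants: 5 3,4-bis(benzyloxy)benzaldehyde
Product: 6 1,2-bis(benzyloxy)-4-ethynylbenzene
Conditions: dimethyl (1-diazo-2-oxopropyl)phosphonate (1.2 equiv), K2CO3 (2 equiv), MeOH–THF, rt
Reagents that add atoms: dimethyl (1-diazo-2-oxopropyl)phosphonate, COP(=O)(OC)C(=[N+]=[N-])C(C)=O
Why: Seyferth–Gilbert homologation in the Bestmann–Ohira variant: methanolysis of the acetyl group frees the diazomethylphosphonate anion, which olefinates the aldehyde, and loss of N2 with a 1,2-hydrogen shift gives the terminal alkyne. The mild carbonate base leaves the benzyl ethers untouched.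

Step 4
Reactants: 4 potassium 2,6-bis(benzyloxy)-4-hydroxy-3-iodophenyl sulfate; 6 1,2-bis(benzyloxy)-4-ethynylbenzene; 7 carbon monoxide
Product: 10 potassium 5,7-bis(benzyloxy)-2-[3,4-bis(benzyloxy)phenyl]-4-oxo-4H-chromen-6-yl sulfate, via ynone 8 (not isolated), via enaminone 9 (not isolated)
Conditions: PdCl2(dppf) (5 mol %), CO (10 bar), Et2NH–DMF, 90 °C, autoclave; aq KHCO3/KCl wash
Reagents that add atoms: carbon monoxide 7, [C-]#[O+]; diethylamine, CCNCC (its atoms stand only in intermediate 9 and leave again on ring closure)
Why: This is the known three-component flavone synthesis from a 2-iodophenol, CO and a terminal arylalkyne, a carbonylative Sonogashira coupling followed by annulation. Zerovalent palladium formed from PdCl2(dppf) inserts into the C–I bond of 4, CO inserts to give the aroyl–palladium species, and amine-assisted transfer of the alkynyl group of 6 with reductive elimination forges C4a–C4 and C4–C3 in ynone 8. Et2NH adds to C2 of 8 to give enaminone 9, and the phenol on C8a displaces the amine at C2 by addition–elimination, so ring C closes in the 6-endo mode (O1–C2) and emerges as the aromatic γ-pyrone. No stereocentre is formed. CO insertion must outrun direct alkynyl transfer, which is secured by CO pressure, the absence of copper and the fast migratory insertion of an electron-rich aryl–palladium bond with two ortho substituents. Six-membered closure must beat 5-exo closure, which the amine relay through 9 secures by making C2 the only electrophilic carbon within reach of the phenol. Capture of the aroyl–palladium species by Et2NH is slowed by the two ortho substituents, whereas the slim alkynyl ligand is hardly affected. The ring fusion is fixed by the iodine standing next to the only free hydroxyl, and the medium is basic throughout, so the sulfate monoanion and all four benzyl ethers persist.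

Step 5
Reactants: 10 potassium 5,7-bis(benzyloxy)-2-[3,4-bis(benzyloxy)phenyl]-4-oxo-4H-chromen-6-yl sulfate
Product: 12 target, via potassium salt 11 (not isolated)
Conditions: H2 (1 atm), Pd/C (10 wt % Pd), THF–MeOH–H2O, rt, stopped after uptake of 4 equiv; filtration under argon; HCl (1.0 equiv, aq), 0 °C; C18 desalting (H2O, then MeOH); freeze-drying
Reagents that add atoms: none
Why: Catalytic hydrogenolysis of aryl benzyl ethers is neutral and is tolerated by aryl sulfate salts, and stopping at four equivalents of H2 should spare the C2=C3 bond of the pyrone. One equivalent of cold HCl protonates 11 and reversed-phase desalting removes the inorganic salt; cold and short handling avoids acid-catalysed S–O cleavage and air oxidation of the free polyphenol.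

## Compound list

1 | 3,5-bis(benzyloxy)phenol | Oc1cc(OCc2ccccc2)cc(OCc2ccccc2)c1 | starting material
2 | potassium peroxydisulfate | [K+].[K+].[O-]S(=O)(=O)OOS(=O)(=O)[O-] | starting material
3 | potassium 2,6-bis(benzyloxy)-4-hydroxyphenyl sulfate | [K+].[O-]S(=O)(=O)Oc1c(OCc2ccccc2)cc(O)cc1OCc1ccccc1 | intermediate
4 | potassium 2,6-bis(benzyloxy)-4-hydroxy-3-iodophenyl sulfate | [K+].[O-]S(=O)(=O)Oc1c(OCc2ccccc2)cc(O)c(I)c1OCc1ccccc1 | intermediate
5 | 3,4-bis(benzyloxy)benzaldehyde | O=Cc1ccc(OCc2ccccc2)c(OCc2ccccc2)c1 | starting material
6 | 1,2-bis(benzyloxy)-4-ethynylbenzene | C#Cc1ccc(OCc2ccccc2)c(OCc2ccccc2)c1 | intermediate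
7 | carbon monoxide | [C-]#[O+] | starting material
8 | potassium 2,6-bis(benzyloxy)-3-{3-[3,4-bis(benzyloxy)phenyl]prop-2-ynoyl}-4-hydroxyphenyl sulfate (ynone) | [K+].[O-]S(=O)(=O)Oc1c(OCc2ccccc2)cc(O)c(C(=O)C#Cc2ccc(OCc3ccccc3)c(OCc3ccccc3)c2)c1OCc1ccccc1 | intermediate
9 | potassium 2,6-bis(benzyloxy)-3-{(E)-3-[3,4-bis(benzyloxy)phenyl]-3-(diethylamino)prop-2-enoyl}-4-hydroxyphenyl sulfate (enaminone; push–pull alkene, geometry of no consequence) | [K+].[O-]S(=O)(=O)Oc1c(OCc2ccccc2)cc(O)c(C(=O)/C=C(/N(CC)CC)c2ccc(OCc3ccccc3)c(OCc3ccccc3)c2)c1OCc1ccccc1 | intermediate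
10 | potassium 5,7-bis(benzyloxy)-2-[3,4-bis(benzyloxy)phenyl]-4-oxo-4H-chromen-6-yl sulfate | [K+].[O-]S(=O)(=O)Oc1c(OCc2ccccc2)cc2oc(-c3ccc(OCc4ccccc4)c(OCc4ccccc4)c3)cc(=O)c2c1OCc1ccccc1 | intermediate
11 | potassium 2-(3,4-dihydroxyphenyl)-5,7-dihydroxy-4-oxo-4H-chromen-6-yl sulfate | [K+].[O-]S(=O)(=O)Oc1c(O)cc2oc(-c3ccc(O)c(O)c3)cc(=O)c2c1O | intermediate
12 | 2-(3,4-dihydroxyphenyl)-5,7-dihydroxy-4-oxo-4H-chromen-6-yl hydrogen sulfate | O=c1cc(-c2ccc(O)c(O)c2)oc2cc(O)c(OS(=O)(=O)O)c(O)c12 | target

## Step count and least certain steps

Total step count: 5. Longest linear sequence: 4 steps (steps 1, 2, 4, 5); step 3 runs in parallel.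

**Step 4 (key step).**
- What may go wrong: oxidative addition may be slow at an electron-rich C–I bond with two ortho substituents. Hydrodeiodination, alkynyl transfer ahead of CO insertion, and capture of the aroyl–palladium species by the amine may compete. The potassium salt may be poorly soluble.
- Why: all of these compete at the same palladium centre, and the substrate is more hindered and more polar than the usual 2-iodophenols.
- Fallback: build ring C without palladium and without CO, in basic media only. It sets out from aldehyde 5 (with 2 used again) and comes back at 10.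
  - The catalogue ketone 1-[2,4-bis(benzyloxy)-6-hydroxyphenyl]ethanone F1 is submitted to the Elbs oxidation with 2 under the conditions of step 1. This is the classical substrate class for the reaction. It should give potassium 3-acetyl-2,6-bis(benzyloxy)-4-hydroxyphenyl sulfate F2.
  - Claisen–Schmidt condensation of F2 with 5 (KOH, EtOH) should give the chalcone potassium 2,6-bis(benzyloxy)-3-{(E)-3-[3,4-bis(benzyloxy)phenyl]prop-2-enoyl}-4-hydroxyphenyl sulfate F3.
  - In hot pyridine F3 should close by oxa-Michael addition to the racemic flavanone potassium 5,7-bis(benzyloxy)-2-[3,4-bis(benzyloxy)phenyl]-4-oxochroman-6-yl sulfate F4. I2 in the same pyridine solution dehydrogenates F4 to 10.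

**Step 1.**
- What may go wrong: conversion may be low because 2 is also consumed in side oxidations. Attack may occur at an ortho carbon, since all three free ring carbons are activated by three oxygens. Further oxidation to quinoid material and losses on isolating an amphiphilic salt from water are also possible.
- Fallback: make the C6–O bond and the O6–S bond separately. It sets out from 1 and comes back at 3.
  - Teuber oxidation of 1 with (KSO3)2NO should give 2,6-bis(benzyloxy)-1,4-benzoquinone F5.
  - Na2S2O4 reduces F5 to 2,6-bis(benzyloxy)benzene-1,4-diol F6.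
  - The unhindered hydroxyl is acetylated selectively (Ac2O, 1 equiv, pyridine, 0 °C) to 3,5-bis(benzyloxy)-4-hydroxyphenyl acetate F7.
  - The remaining hindered hydroxyl is O-sulfated (SO3·pyridine, then K2CO3) to potassium 4-acetoxy-2,6-bis(benzyloxy)phenyl sulfate F8.
  - Methanolysis of the acetate (K2CO3, MeOH) gives 3.

**Step 2.**
- What may go wrong: a second iodination may occur at the equivalent ortho carbon, because one iodine deactivates this ring only slightly. The iodonium source may oxidise the quinol monosulfate by two electrons with loss of the sulfate. Salts that differ by one iodine may be hard to separate.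
- Fallback: place the iodine before the sulfate, so that the iodinating agent never meets a quinol sulfate and the purification is done on neutral compounds. It sets out from 1 and comes back at 4.
  - Iodination of 1 (N-iodosuccinimide, MeCN, −20 °C) should favour the less crowded carbon between OH and OBn. After chromatography on silica this gives 3,5-bis(benzyloxy)-2-iodophenol F9.
  - The Elbs oxidation of F9 with 2 under the conditions of step 1 then attacks the only para carbon and gives 4.

## Further compounds

F1 | step 4 | 1-[2,4-bis(benzyloxy)-6-hydroxyphenyl]ethanone | CC(=O)c1c(O)cc(OCc2ccccc2)cc1OCc1ccccc1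
F2 | step 4 | potassium 3-acetyl-2,6-bis(benzyloxy)-4-hydroxyphenyl sulfate | [K+].[O-]S(=O)(=O)Oc1c(OCc2ccccc2)cc(O)c(C(C)=O)c1OCc1ccccc1
F3 | step 4 | potassium 2,6-bis(benzyloxy)-3-{(E)-3-[3,4-bis(benzyloxy)phenyl]prop-2-enoyl}-4-hydroxyphenyl sulfate | [K+].[O-]S(=O)(=O)Oc1c(OCc2ccccc2)cc(O)c(C(=O)/C=C/c2ccc(OCc3ccccc3)c(OCc3ccccc3)c2)c1OCc1ccccc1
F4 | step 4 | potassium 5,7-bis(benzyloxy)-2-[3,4-bis(benzyloxy)phenyl]-4-oxochroman-6-yl sulfate (racemic) | [K+].[O-]S(=O)(=O)Oc1c(OCc2ccccc2)cc2OC(c3ccc(OCc4ccccc4)c(OCc4ccccc4)c3)CC(=O)c2c1OCc1ccccc1
F5 | step 1 | 2,6-bis(benzyloxy)-1,4-benzoquinone | O=C1C=C(OCc2ccccc2)C(=O)C(OCc2ccccc2)=C1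
F6 | step 1 | 2,6-bis(benzyloxy)benzene-1,4-diol | Oc1cc(OCc2ccccc2)c(O)c(OCc2ccccc2)c1
F7 | step 1 | 3,5-bis(benzyloxy)-4-hydroxyphenyl acetate | CC(=O)Oc1cc(OCc2ccccc2)c(O)c(OCc2ccccc2)c1
F8 | step 1 | potassium 4-acetoxy-2,6-bis(benzyloxy)phenyl sulfate | [K+].[O-]S(=O)(=O)Oc1c(OCc2ccccc2)cc(OC(C)=O)cc1OCc1ccccc1
F9 | step 2 | 3,5-bis(benzyloxy)-2-iodophenol | Oc1cc(OCc2ccccc2)cc(OCc2ccccc2)c1I
A1 | alternative 1 | 5,7-bis(benzyloxy)-2-[3,4-bis(benzyloxy)phenyl]-6-hydroxy-4H-chromen-4-one | O=c1cc(-c2ccc(OCc3ccccc3)c(OCc3ccccc3)c2)oc2cc(OCc3ccccc3)c(O)c(OCc3ccccc3)c12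
A2 | alternative 1 | (E)-1-[2,4-bis(benzyloxy)-3,6-dihydroxyphenyl]-3-[3,4-bis(benzyloxy)phenyl]prop-2-en-1-one | O=C(/C=C/c1ccc(OCc2ccccc2)c(OCc2ccccc2)c1)c1c(O)cc(OCc2ccccc2)c(O)c1OCc1ccccc1
A3 | alternative 2 | 3,5-bis(benzyloxy)-4-(methoxymethoxy)-2-(trimethylsilyl)phenyl trifluoromethanesulfonate | C[Si](C)(C)c1c(OS(=O)(=O)C(F)(F)F)cc(OCc2ccccc2)c(OCOC)c1OCc1ccccc1
A4 | alternative 2 | 3,5-bis(benzyloxy)-4-(methoxymethoxy)benzyne | C1#CC=C(OCc2ccccc2)C(OCOC)=C1OCc1ccccc1
A5 | alternative 2 | 3-[3,4-bis(benzyloxy)phenyl]prop-2-ynoic acid | OC(=O)C#Cc1ccc(OCc2ccccc2)c(OCc2ccccc2)c1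
A6 | alternative 2 | 5,7-bis(benzyloxy)-2-[3,4-bis(benzyloxy)phenyl]-6-(methoxymethoxy)-4H-chromen-4-one | COCOc1c(OCc2ccccc2)cc2oc(-c3ccc(OCc4ccccc4)c(OCc4ccccc4)c3)cc(=O)c2c1OCc1ccccc1
A7 | alternative 3 | 7-(benzyloxy)-2-[3,4-bis(benzyloxy)phenyl]-5-hydroxy-4H-chromen-4-one | O=c1cc(-c2ccc(OCc3ccccc3)c(OCc3ccccc3)c2)oc2cc(OCc3ccccc3)cc(O)c12
A8 | alternative 3 | potassium 7-(benzyloxy)-2-[3,4-bis(benzyloxy)phenyl]-5-hydroxy-4-oxo-4H-chromen-8-yl sulfate | [K+].[O-]S(=O)(=O)Oc1c(OCc2ccccc2)cc(O)c2c1oc(-c1ccc(OCc3ccccc3)c(OCc3ccccc3)c1)cc2=O
A9 | alternative 3 | potassium 6-(benzyloxy)-3-{3-[3,4-bis(benzyloxy)phenyl]-3-oxopropanoyl}-2,4-dihydroxyphenyl sulfate | [K+].[O-]S(=O)(=O)Oc1c(OCc2ccccc2)cc(O)c(C(=O)CC(=O)c2ccc(OCc3ccccc3)c(OCc3ccccc3)c2)c1O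
A10 | alternative 3 | potassium 7-(benzyloxy)-2-[3,4-bis(benzyloxy)phenyl]-5-hydroxy-4-oxo-4H-chromen-6-yl sulfate | [K+].[O-]S(=O)(=O)Oc1c(OCc2ccccc2)cc2oc(-c3ccc(OCc4ccccc4)c(OCc4ccccc4)c3)cc(=O)c2c1O
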